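**Retrosynthetic overview**
- Plakortolide K ⇐ diimide reduction ⇐ cross-metathesis of a C6-allyl bicyclic peroxide with 11-phenylundec-1-ene; the chain is grown last on the intact peroxide.
- C6 quaternary centre ⇐ axial allylation of a lactone-fused cyclic peroxycarbenium ion (from a C6 methoxy peroxyketal), cis to the lactone oxygen.
- 1,2-Dioxane ring (formed second) ⇐ intramolecular conjugate addition of a C6 hydroperoxide (an ozone-derived hydroperoxy ketal) to C3 of a Δ2-butenolide, as in the biosynthesis; cis-fusion sets C3.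
- Butenolide ring (formed first) ⇐ Z-olefination/lactonisation of a lactol from a Seebach dioxolanone; C4 comes from (S)-lactic acid by methallylation with self-regeneration of the stereocentre.

Assumption: the presumed biosynthesis is taken as lactonisation of a polyketide 4-hydroxy-2-enoic acid to a Δ2-butenolide followed by intramolecular conjugate addition of a C6 hydroperoxide to C3; polyketide numbering (C1 = lactone carbonyl, C18 = benzylic carbon) is used for all bicyclic compounds, and the target is (3R,4R,6S).

**Step 1**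
Reactants: 1 (S)-lactic acid; 2 pivalaldehyde (2,2-dimethylpropanal)
Product: 3 (2S,5S)-2-tert-butyl-5-methyl-1,3-dioxolan-4-one
Conditions: TsOH·H2O (cat.), H2SO4 (cat.), pentane, reflux, Dean–Stark; recrystallise (Et2O/pentane, −78 °C)
Reagents that add atoms: none
Why: Acid-catalysed acetalisation of the α-hydroxy acid (Seebach dioxolanone formation) gives mainly the cis-acetal, which low-temperature crystallisation brings to a single diastereomer; the lactate centre is untouched and the acetal centre (2S) follows from the thermodynamic cis preference.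

**Step 2**
Reactants: 3 (2S,5S)-2-tert-butyl-5-methyl-1,3-dioxolan-4-one; 4 3-bromo-2-methylprop-1-ene (methallyl bromide)
Product: 6 (2S,5R)-2-tert-butyl-5-methyl-5-(2-methylprop-2-en-1-yl)-1,3-dioxolan-4-one, via lithium enolate 5 (not isolated)
Conditions: LiN(iPr)2 (commercial LDA solution), THF, −78 °C; then 4, −78 → −30 °C
Reagents that add atoms: none
Why: Seebach alkylation with self-regeneration of the stereocentre: the planar lithium enolate is alkylated anti to the tert-butyl group of the acetal, so the methallyl group takes the place of the original hydrogen and fixes the quaternary C4 of the target (5R here, dr about 95:5 or better).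

**Step 3**
Reactants: 6 (2S,5R)-2-tert-butyl-5-methyl-5-(2-methylprop-2-en-1-yl)-1,3-dioxolan-4-one
Product: 9 (R)-5-methyl-5-(2-methylprop-2-en-1-yl)furan-2(5H)-one, via lactol 7 (not isolated), via Z-hydroxy enoate 8 (not isolated)
Conditions: iBu2AlH, CH2Cl2, −78 °C, aqueous work-up; crude lactol, then NaH, (PhO)2P(O)CH2CO2Et (2.5 equiv), THF, −78 → 0 °C
Reagents that add atoms: ethyl 2-(diphenoxyphosphoryl)acetate, CCOC(=O)CP(=O)(Oc1ccccc1)Oc1ccccc1
Why: Half-reduction of the acylal lactone to the lactol is followed by an Ando Z-selective Horner–Wadsworth–Emmons olefination of its open hydroxy-aldehyde form (the hemiacetal loses pivalaldehyde), and the freed tertiary hydroxyl lactonises onto the Z-ester to close the butenolide (first ring) without touching the quaternary stereocentre.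

**Step 4**
Reactants: 9 (R)-5-methyl-5-(2-methylprop-2-en-1-yl)furan-2(5H)-one
Product: 12 (3R,4R)-3,6-epidioxy-4-hydroxy-6-methoxy-4-methylheptanoic acid 1,4-lactone (cis-fused; both C6 epimers), via carbonyl oxide 10 (not isolated), via hydroperoxy ketal 11 (not isolated)
Conditions: O3, CH2Cl2/MeOH (3:1), −78 °C; concentrate cold; then Et2NH (0.3 equiv), CF3CH2OH, 0 °C → rt
Reagents that add atoms: ozone, [O-][O+]=O; methanol, CO
Why: Criegee ozonolysis of the electron-rich 1,1-disubstituted alkene (the conjugated butenolide alkene is far slower) gives formaldehyde and the more substituted ketone O-oxide, which methanol traps as the hydroperoxy ketal, and its OOH group then closes the 1,2-dioxane (second ring) by a Kobayashi-type amine-mediated intramolecular peroxy-Michael addition to C3 of the butenolide, the short tether from C4 allowing only cis ring fusion and so setting C3 as R.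

**Step 5**
Reactants: 12 (3R,4R)-3,6-epidioxy-4-hydroxy-6-methoxy-4-methylheptanoic acid 1,4-lactone
Product: 14 (3R,4R,6S)-3,6-epidioxy-4-hydroxy-4,6-dimethylnon-8-enoic acid 1,4-lactone, via peroxycarbenium triflate 13 (not isolated)
Conditions: CH2=CHCH2SiMe3 (3 equiv), Me3SiOTf (0.3 equiv), CH2Cl2, −78 → −40 °C
Reagents that add atoms: allyltrimethylsilane, C=CC[Si](C)(C)C
Why: Hosomi–Sakurai allylation of a cyclic peroxycarbenium ion (Dussault-type substitution of a peroxyketal): in the favoured half-chair the C4 methyl group and the C3–C2 bond are pseudo-equatorial and the lactone oxygen is pseudo-axial, so chair-like axial attack at C6 occurs cis to the lactone oxygen (the other chair-like path is syn-axial to the C4 methyl group), which places the new chain trans to the C4 methyl group and sets C6 as S.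

**Step 6**
Reactants: 15 11-bromoundec-1-ene; 16 phenylmagnesium bromide
Product: 17 11-phenylundec-1-ene
Conditions: FeCl3 (5 mol %), TMEDA (1.2 equiv), THF, 0 °C, slow addition of 16
Reagents that add atoms: none
Why: Iron-catalysed Kumada-type cross-coupling of an aryl Grignard reagent with a primary alkyl bromide (Nakamura conditions) forms the aryl–alkyl bond without touching the remote terminal alkene, and no stereocentre is involved.

**Step 7**
Reactants: 14 (3R,4R,6S)-3,6-epidioxy-4-hydroxy-4,6-dimethylnon-8-enoic acid 1,4-lactone; 17 11-phenylundec-1-ene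
Product: 18 (3R,4R,6S)-3,6-epidioxy-4-hydroxy-4,6-dimethyl-18-phenyloctadec-8-enoic acid 1,4-lactone (E/Z mixture)
Conditions: 17 (3 equiv), second-generation Hoveyda–Grubbs catalyst RuCl2(=CH–C6H4-2-OiPr)(1,3-dimesitylimidazolidin-2-ylidene) (5 mol %), CH2Cl2, 40 °C
Reagents that add atoms: none
Why: Olefin cross-metathesis of two unhindered monosubstituted alkenes with a phosphine-free ruthenium alkylidene that tolerates dialkyl peroxides and lactones, driven by loss of ethylene and excess of the cheap partner; the E/Z ratio is irrelevant because the alkene is reduced next and no stereocentre is touched.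

**Step 8**
Reactants: 18 (3R,4R,6S)-3,6-epidioxy-4-hydroxy-4,6-dimethyl-18-phenyloctadec-8-enoic acid 1,4-lactone
Product: 19 plakortolide K, (3R,4R,6S)-3,6-epidioxy-4-hydroxy-4,6-dimethyl-18-phenyloctadecanoic acid 1,4-lactone
Conditions: KO2CN=NCO2K (excess), AcOH, MeOH/CH2Cl2, 0 °C → rt
Reagents that add atoms: none
Why: Diimide reduction: diimide made in the flask from the azodicarboxylate transfers two hydrogen atoms to the isolated disubstituted alkene in a concerted syn fashion and, unlike catalytic hydrogenation, leaves the O–O bond, the lactone and the arene intact, so all three stereocentres are carried through unchanged.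

**Compound list**
1 | (S)-lactic acid | C[C@H](O)C(=O)O | starting material
2 | pivalaldehyde (2,2-dimethylpropanal) | CC(C)(C)C=O | starting material
3 | (2S,5S)-2-tert-butyl-5-methyl-1,3-dioxolan-4-one (cis) | C[C@@H]1O[C@H](C(C)(C)C)OC1=O | intermediate
4 | 3-bromo-2-methylprop-1-ene (methallyl bromide) | C=C(C)CBr | starting material
5 | lithium (2S)-2-tert-butyl-5-methyl-1,3-dioxol-4-olate (lithium enolate of 3) | CC1=C([O-])O[C@@H](C(C)(C)C)O1.[Li+] | intermediate
6 | (2S,5R)-2-tert-butyl-5-methyl-5-(2-methylprop-2-en-1-yl)-1,3-dioxolan-4-one | C[C@]1(CC(C)=C)O[C@H](C(C)(C)C)OC1=O | intermediate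
7 | (2S,5R)-2-tert-butyl-5-methyl-5-(2-methylprop-2-en-1-yl)-1,3-dioxolan-4-ol (lactol; both C4 epimers) | C[C@]1(CC(C)=C)O[C@H](C(C)(C)C)OC1O | intermediate
8 | ethyl (R,Z)-4-hydroxy-4,6-dimethylhepta-2,6-dienoate | CCOC(=O)/C=C\[C@](C)(O)CC(C)=C | intermediate
9 | (R)-5-methyl-5-(2-methylprop-2-en-1-yl)furan-2(5H)-one | C[C@]1(CC(C)=C)OC(=O)C=C1 | intermediate
10 | (R)-5-methyl-5-(2-oxopropyl)furan-2(5H)-one O-oxide (carbonyl oxide at C6) | C[C@]1(CC(C)=[O+][O-])OC(=O)C=C1 | intermediate
11 | (R)-5-(2-hydroperoxy-2-methoxypropyl)-5-methylfuran-2(5H)-one (both epimers at the ketal carbon) | C[C@]1(CC(C)(OC)OO)OC(=O)C=C1 | intermediate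
12 | (3R,4R)-3,6-epidioxy-4-hydroxy-6-methoxy-4-methylheptanoic acid 1,4-lactone (cis-fused 1,2-dioxane–γ-lactone; both C6 epimers) | COC1(C)C[C@@]2(C)OC(=O)C[C@H]2OO1 | intermediate
13 | (3R,4R)-configured cyclic peroxycarbenium ion (cation at C6 of 12 after loss of methoxide) as its triflate | C[C+]1C[C@@]2(C)OC(=O)C[C@H]2OO1.[O-]S(=O)(=O)C(F)(F)F | intermediate
14 | (3R,4R,6S)-3,6-epidioxy-4-hydroxy-4,6-dimethylnon-8-enoic acid 1,4-lactone | C[C@]1(CC=C)C[C@@]2(C)OC(=O)C[C@H]2OO1 | intermediate
15 | 11-bromoundec-1-ene | C=CCCCCCCCCCBr | starting material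
16 | phenylmagnesium bromide | Br[Mg]c1ccccc1 | starting material
17 | 11-phenylundec-1-ene | C=CCCCCCCCCCc1ccccc1 | intermediate
18 | (3R,4R,6S)-3,6-epidioxy-4-hydroxy-4,6-dimethyl-18-phenyloctadec-8-enoic acid 1,4-lactone (E/Z) | C[C@]1(CC=CCCCCCCCCCc2ccccc2)C[C@@]2(C)OC(=O)C[C@H]2OO1 | intermediate
19 | plakortolide K, (3R,4R,6S)-3,6-epidioxy-4-hydroxy-4,6-dimethyl-18-phenyloctadecanoic acid 1,4-lactone | C[C@]1(CCCCCCCCCCCCc2ccccc2)C[C@@]2(C)OC(=O)C[C@H]2OO1 | target

**Step count and risks**
Total steps: 8. Longest linear sequence: 7 (steps 1, 2, 3, 4, 5, 7, 8 from (S)-lactic acid); step 6 is a one-step side branch.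

Risk 1, step 4: the primary ozonide may cleave partly the other way (ketone plus formaldehyde O-oxide), and the amine may cause elimination instead of cyclisation. Fallback, setting out from 9 and coming back at 11: take the peroxide oxygens from H2O2 instead of ozone. Ozonolysis of 9 in CH2Cl2 at −78 °C with Me2S work-up gives, whatever the direction of cleavage, the methyl ketone (R)-5-methyl-5-(2-oxopropyl)furan-2(5H)-one F1. Perketalisation of F1 with H2O2·urea and Sc(OTf)3 (cat.) in MeOH gives hydroperoxy ketal 11, which is cyclised with Et2NH in CF3CH2OH to 12 as before.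

Risk 2, step 5: the peroxyketal may ionise by ring opening instead of loss of methoxide, or the facial selectivity at C6 may be lower than the chair model predicts. Fallback, setting out from 9 and 15 and coming back at 19: make the tertiary C6 hydroperoxide directly and accept separation of C6 epimers. Li2CuCl4-catalysed coupling of 15 with 2-phenylethylmagnesium bromide gives 13-phenyltridec-1-ene F2. Cross-metathesis of 9 with F2 (second-generation Hoveyda–Grubbs catalyst) gives (R)-5-methyl-5-(2-methyl-14-phenyltetradec-2-en-1-yl)furan-2(5H)-one F3 as an E/Z mixture. Mukaiyama–Isayama hydroperoxysilylation (Co(thd)2, cobalt bis(2,2,6,6-tetramethylheptane-3,5-dionate), cat., O2, Et3SiH, ClCH2CH2Cl, rt) places the peroxide on the more substituted carbon and gives (5R)-5-methyl-5-[2-methyl-14-phenyl-2-(triethylsilylperoxy)tetradecyl]furan-2(5H)-one F4 as both C6 epimers. HCl in MeOH frees (5R)-5-(2-hydroperoxy-2-methyl-14-phenyltetradecyl)-5-methylfuran-2(5H)-one F5. Et2NH in CF3CH2OH then closes F5 by the same peroxy-Michael addition to 19 and its epimer 6-epi-plakortolide K F6, which are separated by chromatography.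

Risk 3, step 3: the hindered α-oxygenated aldehyde may olefinate slowly or with poor Z-selectivity, and it may suffer α-ketol rearrangement under base. Fallback, setting out from 6 and coming back at 9: build the butenolide by ring-closing metathesis instead of Z-olefination. iBu2AlH gives lactol 7 as before; excess Ph3P=CH2 (from Ph3PCH3Br and KOtBu) methylenates its open form, the hemiacetal losing pivalaldehyde, to give (R)-3,5-dimethylhexa-1,5-dien-3-ol F7. Acryloyl chloride, Et3N and DMAP give (R)-3,5-dimethylhexa-1,5-dien-3-yl acrylate F8. Ring-closing metathesis (second-generation Hoveyda–Grubbs catalyst, Ti(OiPr)4, CH2Cl2, 40 °C) between the acrylate and the vinyl group, the 1,1-disubstituted alkene being slower, gives 9.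

**Further compounds**
F1 | step 4 | (R)-5-methyl-5-(2-oxopropyl)furan-2(5H)-one | C[C@]1(CC(C)=O)OC(=O)C=C1
F2 | step 5 | 13-phenyltridec-1-ene | C=CCCCCCCCCCCCc1ccccc1
F3 | step 5 | (R)-5-methyl-5-(2-methyl-14-phenyltetradec-2-en-1-yl)furan-2(5H)-one (E/Z) | C[C@]1(CC(C)=CCCCCCCCCCCCc2ccccc2)OC(=O)C=C1
F4 | step 5 | (5R)-5-methyl-5-[2-methyl-14-phenyl-2-(triethylsilylperoxy)tetradecyl]furan-2(5H)-one (both epimers at the peroxide carbon) | C[C@]1(CC(C)(OO[Si](CC)(CC)CC)CCCCCCCCCCCCc2ccccc2)OC(=O)C=C1
F5 | step 5 | (5R)-5-(2-hydroperoxy-2-methyl-14-phenyltetradecyl)-5-methylfuran-2(5H)-one (both epimers at the peroxide carbon) | C[C@]1(CC(C)(OO)CCCCCCCCCCCCc2ccccc2)OC(=O)C=C1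
F6 | step 5 | 6-epi-plakortolide K, (3R,4R,6R)-3,6-epidioxy-4-hydroxy-4,6-dimethyl-18-phenyloctadecanoic acid 1,4-lactone | C[C@@]1(CCCCCCCCCCCCc2ccccc2)C[C@@]2(C)OC(=O)C[C@H]2OO1
F7 | step 3 | (R)-3,5-dimethylhexa-1,5-dien-3-ol | C[C@](O)(C=C)CC(C)=C
F8 | step 3 | (R)-3,5-dimethylhexa-1,5-dien-3-yl acrylate | C[C@](OC(=O)C=C)(C=C)CC(C)=C
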